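Compare two orders.

all flasks: free catalyst 6.6 mol%

|  | substrate | coupling partner | remark | time |
|---|---|---|---|---|
| teal | 0.0043 M | 0.80 equiv | run made earlier |  |
| red | 0.035 M | 0.80 equiv | run made earlier |  |
| beta | 0.0060 M | 0.800 equiv |  | 8.0 h |
| alpha | 0.012 M | 0.800 equiv |  | 8.0 h |
| zeta | 0.025 M | 0.800 equiv |  | 8.0 h |
| delta | 0.050 M | 0.800 equiv |  | 8.0 h |

| run | time / h | target / % | side product / % | substrate / % |
|---|---|---|---|---|
| teal | 0.833 | 12 | 1 | 78 |
| teal | 1.50 | 21 | 2 | 67 |
| teal | 2.50 | 32 | 4 | 57 |
| teal | 3.00 | 36 | 8 | 53 |
| teal | 4.00 | 44 | 9 | 42 |
| red | 0.333 | 23 | 6 | 65 |
| red | 1.00 | 52 | 20 | 25 |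
| red | 2.00 | 64 | 27 | 4 |
| red | 3.00 | 65 | 28 | 0 |
| red | 4.00 | 65 | 26 | 0 |

(standard deviation of a reading: 1.5 percentage points)

- percent here means substrate units held: one side product counts as two
- "hardly changes" means that all values lie within two and a half points (for a concentration: within two and a half percent of the largest)

- share of target in all that became target or side product for beta, alpha, zeta, delta, in this order
- the shape of the row from first to last (rises all the way / rises, then falls / hardly changes / falls, then rises / falls all the way)

The share asked for, the selectivity to target, compares two rates, that of the path to target and that of the path to side product, so you need their ratio at each concentration. Equivalents and mol% stay the same in every flask, so catalyst scales with substrate. With equivalents and mol% held, equal overall orders give a ratio that does not move with concentration and a flat row: that is the zero of the scale.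

One side product holds two substrate units, so I take its path as second order overall. In teal, target has taken more of the substrate than side product has, so I read the target path from the fractional loss of substrate in the two earlier runs:

teal, to 4.00 h: 0.217 h⁻¹

red, to 1.00 h: 1.39 h⁻¹

A second-order path raises this fractional rate in proportion to concentration, and my reading for the target path falls a little short of that. The shortfall is the order gap, the order of the side path minus that of the target path:

gap = 1 − ln(red rate / teal rate) / ln(red concentration / teal concentration) = 0.115

The last two red readings give a side-to-target ratio of 0.415. Scaling that ratio by concentration raised to the gap, my share for each flask is: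

beta 74.7%, alpha 73.1%, zeta 71.4%, delta 69.8%

The forecast gives 82%, 77%, 73% and 68%, so falls all the way, calling the concentration effect “a weak dependence”.

The flasks give 73.5%, 71.3%, 70.5% and 69.0%, so the row falls all the way.

    substrate + free catalyst → catalyst intermediate A (k = 570 L mol⁻¹ min⁻¹)
    coupling partner + catalyst intermediate A ⇌ catalyst intermediate B (K = 11.0 L mol⁻¹, k = 110 L mol⁻¹ min⁻¹)
    catalyst intermediate B → released group + catalyst intermediate C (k = 1.50 min⁻¹)
    catalyst intermediate C ⇌ free catalyst + target (K = 0.0310 M, k = 1.00 min⁻¹)
    substrate + target → side product (k = 0.320 L mol⁻¹ min⁻¹)

From beta to delta the row shows an order gap of 0.104, beside the 0.115 read from teal and red. Side product forms from substrate and target, and in delta the wearing away of coupling partner accounts for part of the lost share of target: with coupling partner held at its charge, the share of target in delta stands at 81.5% instead of 69.0%.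

The data were generated by integration from invented constants; the scatter is artificial.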